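**Retrosynthetic overview** (drimane numbering: C3 ketone, C4 CMe2, C5/C10 ring fusion, C7=C8, C9 bearing C11H2OAr)
1. Ring A is cut last at C3–C4. C3 acts as an acyl anion (the carbene-bound enaminol of an aldehyde) and C4 is the internal carbon of an isopropenyl group. The proton delivered to =CH2 creates the second C4 methyl, so one isomerisation makes the ketone, the quaternary carbon and the gem-dimethyl group.
2. The aldehyde comes from an allyl group (aldehyde-selective Wacker). The aryl ether comes from umbelliferone and the C11 primary alcohol (Mitsunobu).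
3. C9(H)–C11H2OH comes from a spiro vinyl epoxide (palladium/formate hydrogenolysis with inversion), which comes from the enone C=O and a sulfonium methylide.
4. Quaternary C10 comes from two alpha'-alkylations of (S)-carvone, allyl first and methyl last (anti to isopropenyl). This fixes the cis relation of the two arms that become ring A.
5. Ring order: ring B (with C5 and C7=C8–CH3) and the coumarin are bought. Ring A is the only ring formed, in the final step.

Assumption: the SMILES decodes to (1R,4aS,8aS). This is a cis-fused decalin with 5-H, 10-CH3 and 9-H on one face (called beta here) and C4, C1 and C11 on the other face of ring B (alpha). That is the compound made.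

**Step 1**
Reactants: 1 (S)-(+)-carvone; 2 allyl bromide
Product: 4 (5S,6R)-2-methyl-6-(prop-2-enyl)-5-(prop-1-en-2-yl)cyclohex-2-en-1-one (6-allylcarvone; trans epimer major), via lithium dienolate of carvone 3 (not isolated)
Conditions: LiN(iPr)2 (1.1 equiv), THF, −78 °C; then 2 (1.3 equiv), −78 °C to rt
Reagents that add atoms: allyl bromide C=CCBr
Why: Kinetic alpha'-deprotonation gives the cross-conjugated dienolate 3, which is C-allylated by SN2 (enolate alkylation) mainly anti to the isopropenyl group; the new C–H centre is flattened again in step 2, so its epimer ratio does not matter, and C5 comes unchanged from 1.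

**Step 2**
Reactants: 4 6-allylcarvone; 5 methyl iodide
Product: 7 (5R,6S)-2,6-dimethyl-6-(prop-2-enyl)-5-(prop-1-en-2-yl)cyclohex-2-en-1-one, via lithium dienolate of allylcarvone 6 (not isolated)
Conditions: LiN(iPr)2 (1.2 equiv), THF/DMPU 5:1, −78 to −20 °C; then MeI (3 equiv), −78 to 0 °C
Reagents that add atoms: methyl iodide CI
Why: Enolate alkylation: in the fully substituted dienolate 6, allylic strain with the allyl group pushes the C5 isopropenyl group pseudoaxial, so MeI enters from the opposite face and sets quaternary C10 with methyl trans and allyl cis to the isopropenyl group, the relation that later becomes the cis ring fusion.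

**Step 3**
Reactants: 7 6-allyl-6-methylcarvone; 8 trimethylsulfonium iodide
Product: 9 (3R,7R,8S)-4,8-dimethyl-8-(prop-2-enyl)-7-(prop-1-en-2-yl)-1-oxaspiro[2.5]oct-4-ene (oxygen alpha; CH2 beta)
Conditions: 8 (1.5 equiv), n-BuLi (1.4 equiv), THF, −10 °C; then 7, 0 °C to rt; neutral work-up, used crude
Reagents that add atoms: trimethylsulfonium iodide C[S+](C)C.[I-]
Why: Corey–Chaykovsky epoxidation: the small unstabilised sulfonium ylide adds 1,2 and irreversibly to the enone carbonyl and closes the oxirane, approaching C9 from the beta face (the side of the C10 methyl and 5-H) because the allyl and isopropenyl groups cover the alpha face, so C11 ends beta and oxygen alpha.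

**Step 4**
Reactants: 9 spiro vinyl epoxide
Product: 11 [(1R,5R,6S)-2,6-dimethyl-6-(prop-2-enyl)-5-(prop-1-en-2-yl)cyclohex-2-en-1-yl]methanol, via allylpalladium formate 10 (not isolated)
Conditions: Pd2(dba)3·CHCl3 (2.5 mol %), n-Bu3P (5 mol %), HCO2H (3 equiv), Et3N (1.2 equiv), 1,4-dioxane, rt
Reagents that add atoms: none
Why: Palladium-catalysed formate hydrogenolysis of an alkenyl oxirane: zerovalent palladium ionises the allylic C9–O bond with inversion to give 10 with the metal on the beta face, and after loss of CO2 the hydride passes from the metal (sigma-bound at the less hindered C7) to the more substituted terminus C9 on that same face, which sets 9-beta-H, swings C11 to the alpha face and leaves the C7=C8 alkene in place.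

**Step 5**
Reactants: 11 homoallylic alcohol; 12 umbelliferone (7-hydroxycoumarin)
Product: 13 7-{[(1R,5R,6S)-2,6-dimethyl-6-(prop-2-enyl)-5-(prop-1-en-2-yl)cyclohex-2-en-1-yl]methoxy}-2H-chromen-2-one
Conditions: 12 (1.3 equiv), PPh3, DIAD (1.5 equiv each), THF, 0 °C to rt
Reagents that add atoms: umbelliferone Oc1ccc2ccc(=O)oc2c1
Why: Mitsunobu etherification: the acidic phenol (pKa about 8) displaces the activated oxygen by SN2 at the primary carbon C11, so no stereocentre is touched and the alkenes are inert.

**Step 6**
Reactants: 13 allyl aryl ether; 14 dioxygen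
Product: 15 3-[(1S,2R,6R)-1,3-dimethyl-2-{[(2-oxo-2H-chromen-7-yl)oxy]methyl}-6-(prop-1-en-2-yl)cyclohex-3-en-1-yl]propanal
Conditions: PdCl2(PhCN)2 (12 mol %), CuCl2·2H2O (12 mol %), AgNO2 (6 mol %), t-BuOH/MeNO2 15:1, O2 (1 atm), rt
Reagents that add atoms: dioxygen O=O
Why: Nitrite-modified aldehyde-selective Wacker oxidation: only the monosubstituted alkene binds divalent palladium, the neighbouring quaternary C10 blocks Markovnikov attack so oxygen goes to the terminal carbon, and the 1,1-disubstituted alkene, the trisubstituted alkene and the coumarin do not react.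

**Step 7 (key step)**
Reactants: 15 aldehyde
Product: 17 7-{[(1R,4aS,8aS)-2,5,5,8a-tetramethyl-6-oxo-1,4,4a,5,6,7,8,8a-octahydronaphthalen-1-yl]methoxy}-2H-chromen-2-one (target), via Breslow enaminol 16 (not isolated)
Conditions: 3-(2,4,6-trimethylphenyl)-5,6,7,8-tetrahydro-4H-cyclohepta[d][1,3]thiazol-3-ium perchlorate (20 mol %), DBU (20 mol %), 4 Å MS, 1,4-dioxane (0.02 M), 120 °C, sealed tube
Reagents that add atoms: none
Why: Proposed new method: the carbene adds to the aldehyde and a proton shift gives enaminol 16, in which the former carbonyl carbon C3 is nucleophilic (an acyl anion equivalent); held cis and vicinal to the isopropenyl group on ring B, it can close ring A through a concerted asynchronous ene-type transition state in which the enol O–H proton goes to the terminal =CH2 (making the second C4 methyl) while C3 bonds to the internal, cation-stabilising carbon C4, after which the alkoxide collapses to the C3 ketone and frees the carbene; acyloin formation is reversible at this temperature whereas this bond formation is not, no stereocentre is created, and the cis fusion follows from C5 and C10 already in place; the closest known reaction type is the carbene-catalysed intramolecular hydroacylation of unactivated 1,1-disubstituted alkenes in 2-(allyloxy)benzaldehydes, which gives chromanones with an alpha-quaternary carbon, and the extension here is to an enolisable aliphatic aldehyde, an all-carbon tether and a purely alkyl-substituted alkene.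

**Compound list**
1 | (S)-(+)-carvone | CC1=CC[C@H](C(C)=C)CC1=O | starting material
2 | allyl bromide | C=CCBr | starting material
3 | lithium cross-conjugated dienolate of (S)-carvone | CC1=CC[C@H](C(C)=C)C=C1[O-].[Li+] | intermediate
4 | (5S,6R)-6-allylcarvone (trans epimer major) | CC1=CC[C@H](C(C)=C)[C@@H](CC=C)C1=O | intermediate
5 | methyl iodide | CI | starting material
6 | lithium dienolate of 6-allylcarvone | CC1=CC[C@H](C(C)=C)C(CC=C)=C1[O-].[Li+] | intermediate
7 | (5R,6S)-6-allyl-6-methylcarvone (methyl trans, allyl cis to isopropenyl) | CC1=CC[C@H](C(C)=C)[C@@](CC=C)(C)C1=O | intermediate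
8 | trimethylsulfonium iodide | C[S+](C)C.[I-] | starting material
9 | (3R,7R,8S)-4,8-dimethyl-8-allyl-7-isopropenyl-1-oxaspiro[2.5]oct-4-ene | CC1=CC[C@H](C(C)=C)[C@@](CC=C)(C)[C@@]12CO2 | intermediate
10 | allylpalladium formate: Pd(O2CH)(PBu3) on the beta face of the C7–C8–C9 allyl unit, C11 as free CH2OH (drawn as the C7 sigma-allyl form) | CC1=C(CO)[C@@](C)(CC=C)[C@@H](C(C)=C)C[C@@H]1[Pd-](OC=O)[P+](CCCC)(CCCC)CCCC | intermediate
11 | [(1R,5R,6S)-2,6-dimethyl-6-allyl-5-isopropenylcyclohex-2-en-1-yl]methanol | CC1=CC[C@H](C(C)=C)[C@@](CC=C)(C)[C@@H]1CO | intermediate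
12 | umbelliferone | Oc1ccc2ccc(=O)oc2c1 | starting material
13 | umbelliferyl ether of 11 | CC1=CC[C@H](C(C)=C)[C@@](CC=C)(C)[C@@H]1COc1ccc2ccc(=O)oc2c1 | intermediate
14 | dioxygen | O=O | starting material
15 | (1S,2R,6R)-propanal (allyl of 13 turned into CH2CH2CHO) | CC1=CC[C@H](C(C)=C)[C@@](CCC=O)(C)[C@@H]1COc1ccc2ccc(=O)oc2c1 | intermediate
16 | Breslow enaminol of 15 with the N-mesityl cyclohepta-fused thiazol-2-ylidene | CC1=CC[C@H](C(C)=C)[C@@](CCC(O)=C2SC3=C(CCCCC3)N2c2c(C)cc(C)cc2C)(C)[C@@H]1COc1ccc2ccc(=O)oc2c1 | intermediate
17 | (1R,4aS,8aS)-3-oxo-cis-drim-7-en-11-yl umbelliferyl ether | CC1=CC[C@@H]2C(C)(C)C(=O)CC[C@]2(C)[C@@H]1COc1ccc2ccc(=O)oc2c1 | target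

**Count:** 7 steps in total; the longest linear sequence is 7 steps (from 1).

**Steps most likely to fail, with fallbacks**

Step 7 is the largest risk. The aliphatic aldehyde may self-condense or rest as acyloin. The purely alkyl alkene may be too unreactive. Bridging attack on C8 of the ring alkene is also conceivable. The fallback sets out from 15 and reverses which carbon is activated. Fe(acac)3 and PhSiH3 in EtOH at 60 °C transfer a hydrogen atom to the isopropenyl =CH2, and the resulting tertiary C4 radical adds 6-exo to the aldehyde C=O. This gives the 3-hydroxy cis-drimenyl umbelliferyl ether F1 as a mixture of C3 epimers. Dess–Martin oxidation of both epimers comes back to the route at 17.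

Step 4 is the second risk. Hydride may go to C7 and give the tetrasubstituted C8=C9 alkene, or beta-hydride loss may give a dienol. The fallback sets out from 9 and uses a cationic 1,2-shift instead of a metal hydride. MgBr2·OEt2 in CH2Cl2 at −78 °C opens the allylic C9–O bond, and a C11 hydrogen migrates to C9 anti to the departing oxygen (Meinwald rearrangement). This gives the beta,gamma-unsaturated (1R,5R,6S)-cyclohexene-1-carbaldehyde F2. Reducing it at once with NaBH4 in MeOH, before it can epimerise or conjugate, comes back to the route at 11.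

Step 3 is the third risk. The carbonyl sits between a quaternary carbon and a methyl-bearing alkene carbon, the ylide can deprotonate the gamma position, and the facial ratio is not proven. The fallback sets out from 7 and uses a hydroxymethyl anion equivalent.
- (iPrO)Me2SiCH2MgCl with CeCl3 in THF adds 1,2 from the same beta face to give the tertiary allylic beta-hydroxysilane F3.
- Tamao oxidation (H2O2, KF, KHCO3, MeOH/THF) gives the 1-(hydroxymethyl)cyclohexenol diol F4.
- 1,1'-Carbonyldiimidazole closes it to the spiro cyclic carbonate F5.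
- Under the Pd2(dba)3·CHCl3/n-Bu3P/HCO2H–Et3N conditions of step 4, F5 ionises with inversion and is reduced at C9. This comes back to the route at 11 without passing through the acid-labile epoxide.

**Further compounds**
F1 | step 7 | 7-{[(1R,4aS,8aS)-6-hydroxy-2,5,5,8a-tetramethyl-1,4,4a,5,6,7,8,8a-octahydronaphthalen-1-yl]methoxy}-2H-chromen-2-one (C6 carbinol epimers) | CC1=CC[C@@H]2C(C)(C)C(O)CC[C@]2(C)[C@@H]1COc1ccc2ccc(=O)oc2c1
F2 | step 4 | (1R,5R,6S)-2,6-dimethyl-6-(prop-2-enyl)-5-(prop-1-en-2-yl)cyclohex-2-ene-1-carbaldehyde | CC1=CC[C@H](C(C)=C)[C@@](CC=C)(C)[C@@H]1C=O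
F3 | step 3 | (1R,5R,6S)-1-{[dimethyl(propan-2-yloxy)silyl]methyl}-2,6-dimethyl-6-(prop-2-enyl)-5-(prop-1-en-2-yl)cyclohex-2-en-1-ol | CC1=CC[C@H](C(C)=C)[C@@](CC=C)(C)[C@@]1(O)C[Si](C)(C)OC(C)C
F4 | step 3 | (1R,5R,6S)-1-(hydroxymethyl)-2,6-dimethyl-6-(prop-2-enyl)-5-(prop-1-en-2-yl)cyclohex-2-en-1-ol | CC1=CC[C@H](C(C)=C)[C@@](CC=C)(C)[C@@]1(O)CO
F5 | step 3 | (5R,9R,10S)-6,10-dimethyl-10-(prop-2-enyl)-9-(prop-1-en-2-yl)-1,3-dioxaspiro[4.5]dec-6-en-2-one | CC1=CC[C@H](C(C)=C)[C@@](CC=C)(C)[C@@]12COC(=O)O2
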